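## Analysis of the target

Cathayanon I (17) is a dihydroflavonol, a chroman-4-one made of rings A and C. Ring A carries hydroxyls at C5 and C7, C3 carries a hydroxyl, and C2 carries ring B, which is oxygenated at C2' and C4' and prenylated at C3' and C5'. The only stereocentres are C2 and C3; both are R, which places the C2 aryl group and the C3 hydroxyl trans on ring C. The two prenyl alkenes each sit ortho to a phenol, so strong acid turns them into chromans, and they exclude hydrogenolysis and unselective electrophilic oxidants. Ring C is labile in two ways: a C3 enolate can expel O1 and open the ring, and C2 can ionise with help from the 2'- and 4'-oxygens; either path erases C2, and the C3–C4 ketol can epimerise as well. Ring B is crowded, with an oxygen ortho to C1' and the C3' prenyl group wedged between two oxygens. The difficulty is therefore to set two adjacent stereocentres on an electron-rich ring C that tolerates neither strong acid nor equilibrating base, while two prenyl groups are carried along. The strategy rests on the make-up of ring C: the C4 carbonyl carbon lies between C4a of ring A and C3, and O1 links C8a to C2. A one-carbon carbonyl unit, an ortho C–I/O–H pair on ring A and the two sp carbons of a ring B acetylene therefore account for every atom of ring C. This gives ring C flat, at the flavone level, after which hydride at C2 and oxygen at C3 are added in that order.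

## Retrosynthetic reasoning

**17 to 16.** The last operation is removal of four aryl acetal ethers from the tetrakis-MOM dihydroflavonol 16. Acetal protection is chosen because it survives bases, organometallics, hydride and palladium, and because it leaves by mild acid solvolysis. Benzyl ethers would need hydrogenolysis and methyl ethers a strong Lewis acid, and the prenyl groups tolerate neither. The C3 hydroxyl is left free, so nothing harsher than aryl acetal cleavage is needed at the end.

**16 to 14.** The C3–O bond is cut, leading back to the (2S)-flavanone 14. The forward reaction is hydroxylation of the C3 enolate. The C2 aryl group shields one face of the enolate, so oxygen should enter trans to it. An N-sulfonyloxaziridine is the oxidant of choice because it transfers oxygen to enolates at low temperature and leaves trisubstituted alkenes alone. The descriptor at C2 changes from S in 14 to R in 16 without any spatial change, because the new oxygen raises C3 above C1' in the priority order.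

**14 to 13.** The C2–H bond is cut, leading back to the flavone 13. The forward reaction is an enantioselective conjugate reduction, in which a chiral copper hydride delivers hydride to one face of the planar C2=C3 bond. Setting C2 by hydride addition avoids any cationic or phenoxide-opening pathway at C2, the two ways in which this centre is most easily lost.

**13 to 3, 9 and 10.** This is the central disconnection. Three bonds of ring C are cut at once: C4a–C4, C4–C3 and O1–C2. That leaves the iodophenol 3 (C8a–OH and C4a–I), carbon monoxide 10 (C4) and the arylacetylene 9 (C3 and C2). Cutting here, and not at a single bond of ring C, gives two fragments of similar size that are each a few steps from simple aromatics, and it forms the whole heterocycle in one operation. The forward reaction must achieve carbonylative rather than direct alkynylation, and six-membered rather than five-membered ring closure; a secondary amine as medium addresses the second point.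

**9 to 8, 6, 5 and 4.** The terminal alkyne carbon of 9 is cut off, leading to aldehyde 8 (one-carbon homologation in the forward sense). In 8 the two aryl–CH2 bonds at C3 and C5 are cut, giving dibromide 6 and two equivalents of prenylstannane 7. The bromines of 6 trace back through 5 to 2,4-dihydroxybenzaldehyde 4, where the two hydroxyls direct halogenation to exactly the two positions that must carry prenyl groups. Doing the prenylation on a small aldehyde keeps this uncertain coupling far from the stereocentres.

**3 to 2 and 1.** The C–I bond of 3 is cut, giving the bis-MOM phenol 2, which comes from phloroglucinol 1 by twofold protection. The forward iodination must go ortho to the free hydroxyl and not between the two ethers; iodinating the phenoxide in aqueous bicarbonate is intended to achieve this.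

## Alternatives that were turned down

**Alternative 1: twofold prenylation of a dibromo dihydroflavonol.** The two aryl–CH2 bonds at C3' and C5' are cut last. In the forward sense the dibromide A2, which already has ring C and both stereocentres, is coupled twice with stannane 7 under a zerovalent palladium catalyst with a bulky trialkylphosphine to give A1.
- In its favour: the prenyl groups appear at the very end and never meet an oxidant, a reductant or an enolate. On this point it is stronger than the chosen route.
- Against it: the key step closes no ring and sets no stereocentre, so the whole problem of ring C and of C2 and C3 is moved into the synthesis of A2. The C3' bromide lies between two alkoxy groups and needs forcing conditions, and these act on a protected ketol that can epimerise at C3 or lose O1 by β-elimination. The fifth acetal, on the secondary C3 oxygen, is harder to remove than the aryl ones and pushes the final acid treatment towards conditions that cyclise the prenyl groups.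
- In comparison: the chosen route does the same coupling on aldehyde 6, where failure costs little, and uses its key step to build ring C.

**Alternative 2: ring closure by aryl ether formation at O1–C8a.** The O1–C8a bond is cut. The precursor is the open-chain hydroxy ketone A4, whose C2 alkoxide displaces an ortho fluoride on ring A to give A3.
- In its favour: both stereocentres are set in an acyclic aldol-type precursor and are not touched during ring closure. No enolate of a flavanone is ever formed, which is a real advantage over the chosen route.
- Against it: the fluoride sits on a ring that carries two further alkoxy donors and is activated only by the ortho ketone, so the substitution should be slow. Over that time the alkoxide of a β-hydroxy ketone can undergo retro-aldol cleavage, which destroys both centres, or the silyl group can migrate from O3 to O2 and lead to a five-membered ring. The fluorinated ring A ketone and the anti aldol each need several steps.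
- In comparison: the route would be longer and its risk lies in a step that can erase the stereochemistry, whereas the chosen route sets the stereocentres only after ring C exists.

**Alternative 3: opening of a chalcone epoxide by the ring A phenol.** The O1–C2 bond is cut. The trans-epoxy ketone A6 is attacked at its benzylic carbon by the free ortho phenol, with inversion, to give A5, which is the same compound as 16.
- In its favour: one asymmetric epoxidation sets both stereocentres, the sequence follows the likely biosynthesis, and it reaches 16 without the reduction and hydroxylation steps. In step economy after ring construction it is at least as good as the chosen route.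
- Against it: nucleophilic asymmetric epoxidation is least reliable on chalcones with this many donor groups and with ortho substituents on both rings. The ring A phenol must be masked during epoxidation and then freed selectively. The benzylic epoxide carbon is flanked by a ring with ortho and para oxygens, so opening can turn ionic; C2 then loses its configuration, and attack at the other epoxide carbon gives five-membered products.
- In comparison: the chosen route avoids any cation at C2 by creating that centre through hydride delivery, and its ring-forming step carries no stereochemical burden.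

Key step: step 7

Assumption: the sense of induction in step 8 is assigned by analogy with β-substituted cyclic enones; if the (S)-ligand delivers hydride to the wrong face of C2, its (R)-antipode is used with no other change.

## Route

Step 1
Reactants: 1 phloroglucinol
Product: 2 3,5-bis(methoxymethoxy)phenol
Conditions: MOMCl (2.0 equiv), i-Pr2NEt (2.2 equiv), CH2Cl2/DMF, 0 °C → rt; chromatography, mono- and tris-ethers recycled
Reagents that add atoms: chloromethyl methyl ether, COCCl
Why: O-alkylation of the phenoxides with an α-chloro ether; limiting the reagent to two equivalents should make the bis-ether the main product, and the three hydroxyls are equivalent, so only the degree of alkylation has to be controlled.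

Step 2
Reactants: 2 3,5-bis(methoxymethoxy)phenol
Product: 3 2-iodo-3,5-bis(methoxymethoxy)phenol
Conditions: I2 (1.0 equiv), NaHCO3, THF/H2O, 0 °C
Reagents that add atoms: iodine, II
Why: Electrophilic aromatic iodination of the phenoxide, which should direct to the position ortho to O−, as it does for resorcinol and 3-alkoxyphenols under the same conditions; the position between the two ethers is more hindered, and the acetals are stable to bicarbonate.

Step 3
Reactants: 4 2,4-dihydroxybenzaldehyde
Product: 5 3,5-dibromo-2,4-dihydroxybenzaldehyde
Conditions: Br2 (2.05 equiv), AcOH, rt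
Reagents that add atoms: bromine, BrBr
Why: Electrophilic aromatic bromination; C3 and C5 are the only ring positions ortho or para to both hydroxyls, and C6 is deactivated by the formyl group.

Step 4
Reactants: 5 3,5-dibromo-2,4-dihydroxybenzaldehyde
Product: 6 3,5-dibromo-2,4-bis(methoxymethoxy)benzaldehyde
Conditions: MOMCl (3 equiv), i-Pr2NEt (4 equiv), DMF, 0 °C → rt
Reagents that add atoms: chloromethyl methyl ether, COCCl
Why: O-alkylation of both phenols; the flanking bromines make them acidic, and the small electrophile should reach even the hydroxyl at C4 between two bromines.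

Step 5
Reactants: 6 3,5-dibromo-2,4-bis(methoxymethoxy)benzaldehyde; 7 tributyl(3-methylbut-2-en-1-yl)stannane (2.5 equiv)
Product: 8 2,4-bis(methoxymethoxy)-3,5-bis(3-methylbut-2-en-1-yl)benzaldehyde
Conditions: Pd2(dba)3 (5 mol %), P(t-Bu)3·HBF4 (12 mol %), CsF (5 equiv), dioxane, 90 °C
Reagents that add atoms: none
Why: Twofold Stille coupling; the bulky electron-rich phosphine allows oxidative addition even at the bromide between two alkoxy groups, fluoride activates the stannane, and reductive elimination at the unsubstituted allyl terminus should give the linear prenyl groups. The aldehyde and the acetals are inert.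

Step 6
Reactants: 8 2,4-bis(methoxymethoxy)-3,5-bis(3-methylbut-2-en-1-yl)benzaldehyde
Product: 9 1-ethynyl-2,4-bis(methoxymethoxy)-3,5-bis(3-methylbut-2-en-1-yl)benzene
Conditions: dimethyl (1-diazo-2-oxopropyl)phosphonate (1.5 equiv), K2CO3 (2 equiv), MeOH, 0 °C → rt
Reagents that add atoms: dimethyl (1-diazo-2-oxopropyl)phosphonate, CC(=O)C(=[N+]=[N-])P(=O)(OC)OC
Why: Ohira–Bestmann homologation; methanolysis of the acetyl group frees the diazomethylphosphonate anion, which olefinates the aldehyde, and loss of N2 with 1,2-hydride shift gives the terminal alkyne. The substrate has no enolisable or base-labile site.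

Step 7
Reactants: 3 2-iodo-3,5-bis(methoxymethoxy)phenol; 9 1-ethynyl-2,4-bis(methoxymethoxy)-3,5-bis(3-methylbut-2-en-1-yl)benzene; 10 carbon monoxide
Product: 13 2-[2,4-bis(methoxymethoxy)-3,5-bis(3-methylbut-2-en-1-yl)phenyl]-5,7-bis(methoxymethoxy)-4H-chromen-4-one (tetrakis-MOM diprenylflavone), via ortho-hydroxyaryl ynone 11 (not isolated), via diethylamino enaminone 12 (not isolated)
Conditions: PdCl2(PPh3)2 (5 mol %), CO (10 atm), Et2NH (solvent), 100 °C
Reagents that add atoms: none
Why: Zerovalent palladium, formed in situ from PdCl2(PPh3)2, inserts into the C–I bond of 3, CO insertion gives the aroylpalladium iodide, and amine-assisted transfer of the acetylide of 9 followed by reductive elimination forms C4a–C4 and C4–C3 in ynone 11. Diethylamine then adds to the ynone to give the vinylogous amide 12, and the ortho phenol attacks its β-carbon (C2) and expels the amine, forming O1–C2. Ring C thus closes in the 6-endo mode (6-endo-dig with respect to 11, in practice an addition–elimination on 12). The closest known reaction type is the palladium-catalysed carbonylative coupling of ortho-iodophenols with terminal arylacetylenes in a secondary amine, which gives chromones and flavones. No stereocentre is formed. The step needs carbonylative rather than direct alkynylation, which CO pressure, the absence of a copper co-catalyst and the ready migration of the electron-rich aryl group onto CO should secure. It also needs 6-endo rather than 5-exo closure (aurone), which the enaminone secures because its only electrophilic carbon is C2; closure can occur in one sense only, since 3 has a single free hydroxyl ortho to iodine. The acetal ethers and the unactivated prenyl alkenes are inert to zerovalent and divalent palladium under CO.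

Step 8
Reactants: 13 tetrakis-MOM diprenylflavone
Product: 14 (2S)-2-[2,4-bis(methoxymethoxy)-3,5-bis(3-methylbut-2-en-1-yl)phenyl]-5,7-bis(methoxymethoxy)chroman-4-one
Conditions: Cu(OAc)2·H2O (5 mol %), (S)-DTBM-SEGPHOS (5.5 mol %), (EtO)2MeSiH (1.5 equiv), t-BuOH (1.5 equiv), toluene, 0 °C → rt
Reagents that add atoms: none
Why: Asymmetric conjugate reduction by a bisphosphine copper hydride, a reaction type known for β,β-disubstituted cyclic enones and for chromones; the chiral ligand selects the face of C2 that receives hydride, and t-BuOH protonates the copper enolate at once, so the enolate has no time to expel O1. The trisubstituted prenyl alkenes are not hydrocuprated, and the doubly ortho-oxygenated aryl ketone of 14 should resist 1,2-reduction.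

Step 9
Reactants: 14 (2S)-flavanone
Product: 16 (2R,3R)-3-hydroxy-2-[2,4-bis(methoxymethoxy)-3,5-bis(3-methylbut-2-en-1-yl)phenyl]-5,7-bis(methoxymethoxy)chroman-4-one, via sodium enolate 15 (not isolated)
Conditions: NaN(SiMe3)2 (1.1 equiv), THF, −78 °C; 3-phenyl-2-(phenylsulfonyl)oxaziridine (1.3 equiv), −78 °C; AcOH quench at −78 °C
Reagents that add atoms: 3-phenyl-2-(phenylsulfonyl)oxaziridine, O=S(=O)(N1OC1c1ccccc1)c1ccccc1
Why: Enolate hydroxylation with an N-sulfonyloxaziridine (Davis oxidation); the oxidant should approach C3 of enolate 15 on the face opposite the C2 aryl group, giving the trans ketol, which is also the more stable diastereomer. The reagent does not epoxidise the prenyl alkenes at this temperature, and the cold quench limits ring opening; C2 keeps its spatial arrangement and its descriptor changes from S to R only because C3 now outranks C1'.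

Step 10
Reactants: 16 (2R,3R)-tetrakis-MOM dihydroflavonol
Product: 17 cathayanon I, (2R,3R)-2-[2,4-dihydroxy-3,5-bis(3-methylbut-2-en-1-yl)phenyl]-3,5,7-trihydroxychroman-4-one
Conditions: 3 M aq HCl, MeOH/THF, 40 °C, stopped at full conversion
Reagents that add atoms: none
Why: Acid-catalysed acetal exchange of the four aryl methoxymethyl ethers with methanol; aryl acetals should cleave under conditions milder than those that add a phenol to a prenyl alkene or ionise C2, and a short reaction time should keep both stereocentres intact.

## Compound list

1 | phloroglucinol | Oc1cc(O)cc(O)c1 | starting material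
2 | 3,5-bis(methoxymethoxy)phenol | COCOc1cc(O)cc(OCOC)c1 | intermediate
3 | 2-iodo-3,5-bis(methoxymethoxy)phenol | Oc1cc(OCOC)cc(OCOC)c1I | intermediate
4 | 2,4-dihydroxybenzaldehyde | O=Cc1ccc(O)cc1O | starting material
5 | 3,5-dibromo-2,4-dihydroxybenzaldehyde | O=Cc1cc(Br)c(O)c(Br)c1O | intermediate
6 | 3,5-dibromo-2,4-bis(methoxymethoxy)benzaldehyde | O=Cc1cc(Br)c(OCOC)c(Br)c1OCOC | intermediate
7 | tributyl(3-methylbut-2-en-1-yl)stannane | CC(C)=CC[Sn](CCCC)(CCCC)CCCC | starting material
8 | 2,4-bis(methoxymethoxy)-3,5-bis(3-methylbut-2-en-1-yl)benzaldehyde | O=Cc1cc(CC=C(C)C)c(OCOC)c(CC=C(C)C)c1OCOC | intermediate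
9 | 1-ethynyl-2,4-bis(methoxymethoxy)-3,5-bis(3-methylbut-2-en-1-yl)benzene | C#Cc1cc(CC=C(C)C)c(OCOC)c(CC=C(C)C)c1OCOC | intermediate
10 | carbon monoxide | [C-]#[O+] | starting material
11 | 1-[2-hydroxy-4,6-bis(methoxymethoxy)phenyl]-3-[2,4-bis(methoxymethoxy)-3,5-bis(3-methylbut-2-en-1-yl)phenyl]prop-2-yn-1-one | CC(C)=CCc1cc(C#CC(=O)c2c(O)cc(OCOC)cc2OCOC)c(OCOC)c(CC=C(C)C)c1OCOC | intermediate
12 | 3-(diethylamino)-1-[2-hydroxy-4,6-bis(methoxymethoxy)phenyl]-3-[2,4-bis(methoxymethoxy)-3,5-bis(3-methylbut-2-en-1-yl)phenyl]prop-2-en-1-one (alkene geometry not fixed) | CC(C)=CCc1cc(C(=CC(=O)c2c(O)cc(OCOC)cc2OCOC)N(CC)CC)c(OCOC)c(CC=C(C)C)c1OCOC | intermediate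
13 | 2-[2,4-bis(methoxymethoxy)-3,5-bis(3-methylbut-2-en-1-yl)phenyl]-5,7-bis(methoxymethoxy)-4H-chromen-4-one | CC(C)=CCc1cc(-c2cc(=O)c3c(OCOC)cc(OCOC)cc3o2)c(OCOC)c(CC=C(C)C)c1OCOC | intermediate
14 | (2S)-2-[2,4-bis(methoxymethoxy)-3,5-bis(3-methylbut-2-en-1-yl)phenyl]-5,7-bis(methoxymethoxy)chroman-4-one | CC(C)=CCc1cc([C@H]2Oc3cc(OCOC)cc(OCOC)c3C(=O)C2)c(OCOC)c(CC=C(C)C)c1OCOC | intermediate
15 | sodium (2S)-2-[2,4-bis(methoxymethoxy)-3,5-bis(3-methylbut-2-en-1-yl)phenyl]-5,7-bis(methoxymethoxy)-2H-chromen-4-olate | CC(C)=CCc1cc([C@H]2Oc3cc(OCOC)cc(OCOC)c3C([O-])=C2)c(OCOC)c(CC=C(C)C)c1OCOC.[Na+] | intermediate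
16 | (2R,3R)-3-hydroxy-2-[2,4-bis(methoxymethoxy)-3,5-bis(3-methylbut-2-en-1-yl)phenyl]-5,7-bis(methoxymethoxy)chroman-4-one | CC(C)=CCc1cc([C@H]2Oc3cc(OCOC)cc(OCOC)c3C(=O)[C@@H]2O)c(OCOC)c(CC=C(C)C)c1OCOC | intermediate
17 | cathayanon I, (2R,3R)-2-[2,4-dihydroxy-3,5-bis(3-methylbut-2-en-1-yl)phenyl]-3,5,7-trihydroxychroman-4-one | CC(C)=CCc1cc([C@H]2Oc3cc(O)cc(O)c3C(=O)[C@@H]2O)c(O)c(CC=C(C)C)c1O | target

## Step count and least certain steps

Total: 10 steps. Longest linear sequence: 8 steps (steps 3 to 10, from 4). Ring A is made in 2 steps (steps 1 and 2).

**Step 7 (key step).** Three things may go wrong: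
- alkynylation may outrun CO insertion, leading after cyclisation to a ring-contracted heterocycle without C4;
- the aroylpalladium intermediate may be intercepted by the amine (aminocarbonylation);
- oxidative addition into the electron-rich, doubly ortho-substituted C–I bond may be slow.

Fallback: build ynone 11 without palladium and rejoin the route there. It sets out from 9. Commercial 2,4,6-trihydroxybenzaldehyde F1 is protected with two equivalents of MOMCl and i-Pr2NEt; the hydroxyl hydrogen-bonded to the formyl group stays free, giving 2-hydroxy-4,6-bis(methoxymethoxy)benzaldehyde F2. F2 is deprotonated with LiN(SiMe3)2 and treated with the lithium acetylide of 9 (n-BuLi, THF, −78 → 0 °C) to give the racemic propargylic alcohol F3, which MnO2 in CH2Cl2 should oxidise to 11. Warming 11 in diethylamine then gives 12 and 13 as in the second half of step 7. This fallback also removes the dependence on step 2.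

**Step 8.** The flavone is a vinylogous ester with an ortho-substituted aryl group at C2, so hydride transfer may be slow. Forcing it invites 1,2-reduction at C4, and the facial selectivity may be lower than for simpler chromones. Fallback, from 13: conjugate reduction with LiBH(s-Bu)3 in THF at −78 °C gives the racemic flavanone F4. Kinetic resolution by asymmetric transfer hydrogenation follows, with RhCl(Cp*)(TsDPEN) in the enantiomeric form that reduces the (2R)-ketone, HCO2H/Et3N, to about half conversion. This converts the unwanted enantiomer into the cis-(2R,4R)-flavan-4-ol F5 and leaves 14, where the route is rejoined. Half of the material is lost.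

**Step 9.** Enolate 15 may expel O1 and open ring C; reclosure would erode the configuration at C2. The enolate may also add to the sulfonylimine by-product. Fallback, from 14: soft enolisation with TMSOTf and Et3N in CH2Cl2 at −78 °C gives the trimethylsilyl enol ether F6 without a free enolate. One equivalent of dimethyldioxirane at −78 °C (Rubottom oxidation) gives the 3-trimethylsilyloxy ketone F7; the enol ether is far more nucleophilic than the prenyl alkenes. Citric acid in MeOH at 0 °C then gives 16.

**Step 10.** Protic acid may add the freed phenols across the neighbouring prenyl alkenes, and ionisation at C2, helped by the 2'- and 4'-oxygens, may epimerise that centre. Fallback, from 16: TMSOTf with 2,2'-bipyridyl in CH2Cl2 at 0 °C should exchange each aryl acetal for a silyl ether and silylate the C3 hydroxyl, giving the pentakis(trimethylsilyl) ether F8. Neutral hydrolysis in aqueous THF then gives 17 without exposure to Brønsted acid.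

**Step 2.** Iodination may occur para to the hydroxyl, between the two ethers, or twice. Fallback, from 2: diethylcarbamoyl chloride and K2CO3 give the aryl carbamate F9. Directed ortho-lithiation (s-BuLi, TMEDA, THF, −78 °C) should take place between the carbamate and an acetal oxygen, and quenching with iodine at −78 °C gives the iodo carbamate F10. NaOH in EtOH at reflux then gives 3.

**Step 5.** Coupling may occur at the substituted allyl terminus (reverse prenyl), the second coupling at the hindered C3 bromide may stall, and protodebromination may compete. Fallback, from 6: twofold Stille coupling with allyltributylstannane under the conditions of step 5 gives the diallyl aldehyde F11, with no regiochemical question. Cross-metathesis with 2-methylbut-2-ene, using the second-generation Grubbs catalyst RuCl2(=CHPh)(PCy3)(H2IMes) in CH2Cl2 at 40 °C, then gives 8.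

## Further compounds

F1 | step 7 | 2,4,6-trihydroxybenzaldehyde | O=Cc1c(O)cc(O)cc1O
F2 | step 7 | 2-hydroxy-4,6-bis(methoxymethoxy)benzaldehyde | O=Cc1c(O)cc(OCOC)cc1OCOC
F3 | step 7 | 1-[2-hydroxy-4,6-bis(methoxymethoxy)phenyl]-3-[2,4-bis(methoxymethoxy)-3,5-bis(3-methylbut-2-en-1-yl)phenyl]prop-2-yn-1-ol (racemic) | CC(C)=CCc1cc(C#CC(O)c2c(O)cc(OCOC)cc2OCOC)c(OCOC)c(CC=C(C)C)c1OCOC
F4 | step 8 | racemic 2-[2,4-bis(methoxymethoxy)-3,5-bis(3-methylbut-2-en-1-yl)phenyl]-5,7-bis(methoxymethoxy)chroman-4-one | CC(C)=CCc1cc(C2CC(=O)c3c(OCOC)cc(OCOC)cc3O2)c(OCOC)c(CC=C(C)C)c1OCOC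
F5 | step 8 | (2R,4R)-2-[2,4-bis(methoxymethoxy)-3,5-bis(3-methylbut-2-en-1-yl)phenyl]-5,7-bis(methoxymethoxy)chroman-4-ol | CC(C)=CCc1cc([C@@H]2Oc3cc(OCOC)cc(OCOC)c3[C@H](O)C2)c(OCOC)c(CC=C(C)C)c1OCOC
F6 | step 9 | (2S)-2-[2,4-bis(methoxymethoxy)-3,5-bis(3-methylbut-2-en-1-yl)phenyl]-5,7-bis(methoxymethoxy)-4-(trimethylsilyloxy)-2H-chromene | CC(C)=CCc1cc([C@H]2Oc3cc(OCOC)cc(OCOC)c3C(O[Si](C)(C)C)=C2)c(OCOC)c(CC=C(C)C)c1OCOC
F7 | step 9 | (2R,3R)-2-[2,4-bis(methoxymethoxy)-3,5-bis(3-methylbut-2-en-1-yl)phenyl]-5,7-bis(methoxymethoxy)-3-(trimethylsilyloxy)chroman-4-one | CC(C)=CCc1cc([C@H]2Oc3cc(OCOC)cc(OCOC)c3C(=O)[C@@H]2O[Si](C)(C)C)c(OCOC)c(CC=C(C)C)c1OCOC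
F8 | step 10 | (2R,3R)-2-[2,4-bis(trimethylsilyloxy)-3,5-bis(3-methylbut-2-en-1-yl)phenyl]-3,5,7-tris(trimethylsilyloxy)chroman-4-one | CC(C)=CCc1cc([C@H]2Oc3cc(O[Si](C)(C)C)cc(O[Si](C)(C)C)c3C(=O)[C@@H]2O[Si](C)(C)C)c(O[Si](C)(C)C)c(CC=C(C)C)c1O[Si](C)(C)C
F9 | step 2 | 3,5-bis(methoxymethoxy)phenyl diethylcarbamate | CCN(CC)C(=O)Oc1cc(OCOC)cc(OCOC)c1
F10 | step 2 | 2-iodo-3,5-bis(methoxymethoxy)phenyl diethylcarbamate | CCN(CC)C(=O)Oc1cc(OCOC)cc(OCOC)c1I
F11 | step 5 | 3,5-diallyl-2,4-bis(methoxymethoxy)benzaldehyde | O=Cc1cc(CC=C)c(OCOC)c(CC=C)c1OCOC
A1 | alternative 1 | (2R,3R)-3,5,7,2',4'-pentakis(methoxymethoxy)-3',5'-diprenylflavanone | CC(C)=CCc1cc([C@H]2Oc3cc(OCOC)cc(OCOC)c3C(=O)[C@@H]2OCOC)c(OCOC)c(CC=C(C)C)c1OCOC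
A2 | alternative 1 | (2R,3R)-3',5'-dibromo-3,5,7,2',4'-pentakis(methoxymethoxy)flavanone | Brc1cc([C@H]2Oc3cc(OCOC)cc(OCOC)c3C(=O)[C@@H]2OCOC)c(OCOC)c(Br)c1OCOC
A3 | alternative 2 | (2R,3R)-3-O-(tert-butyldimethylsilyl)-5,7,2',4'-tetrakis(methoxymethoxy)-3',5'-diprenyl dihydroflavonol | CC(C)=CCc1cc([C@H]2Oc3cc(OCOC)cc(OCOC)c3C(=O)[C@@H]2O[Si](C)(C)C(C)(C)C)c(OCOC)c(CC=C(C)C)c1OCOC
A4 | alternative 2 | (2R,3R)-2-(tert-butyldimethylsilyloxy)-1-[2-fluoro-4,6-bis(methoxymethoxy)phenyl]-3-hydroxy-3-[2,4-bis(methoxymethoxy)-3,5-bis(3-methylbut-2-en-1-yl)phenyl]propan-1-one | CC(C)=CCc1cc([C@@H](O)[C@@H](O[Si](C)(C)C(C)(C)C)C(=O)c2c(F)cc(OCOC)cc2OCOC)c(OCOC)c(CC=C(C)C)c1OCOC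
A5 | alternative 3 | (2R,3R)-5,7,2',4'-tetrakis(methoxymethoxy)-3',5'-diprenyl dihydroflavonol (identical with 16) | CC(C)=CCc1cc([C@H]2Oc3cc(OCOC)cc(OCOC)c3C(=O)[C@@H]2O)c(OCOC)c(CC=C(C)C)c1OCOC
A6 | alternative 3 | [(2R,3S)-3-[2,4-bis(methoxymethoxy)-3,5-bis(3-methylbut-2-en-1-yl)phenyl]oxiran-2-yl][2-hydroxy-4,6-bis(methoxymethoxy)phenyl]methanone | CC(C)=CCc1cc([C@@H]2O[C@H]2C(=O)c2c(O)cc(OCOC)cc2OCOC)c(OCOC)c(CC=C(C)C)c1OCOC
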